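**Retrosynthetic overview**
- Feature: in ring C the chain C4–C3–C2 carries oxygen at both ends (C4=O and C2–O1). It joins ring A (through C4a) to ring B (at C2), so it is a hidden 1,3-diaryl-1,3-dicarbonyl unit. That unit maps onto a 3,5-diarylisoxazole with ring A on isoxazole C3 and ring B on isoxazole C5.
- Ring C is opened at O1–C2 (cyclodehydration of the C8a phenol onto the ring B carbonyl). C4=O is traced back to the C4–NH2 of an enaminone, which comes from N–O hydrogenolysis of isoxazole 8.
- Key disconnection: the isoxazole C3–C4 and O1–C5 bonds, giving the ring A nitrile oxide 7 and the ring B arylacetylene 6.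
- 7 comes from the oxime of benzylated aldehyde 1. 6 comes from benzylated aldehyde 4 by one-carbon homologation.
- Ring order: rings A and B are bought, the isoxazole is built in step 5 and opened in step 6, and pyranone ring C is closed in step 7.

Key step: step 5

Assumption: 1 and 4 are taken as catalogue chemicals; the target has no stereocentre, so the descriptors E (oxime 3) and Z (enaminone 9) are transient geometries that are not carried into 11.

**Step 1**
Reactants: 1 2-hydroxy-3,4-dimethoxybenzaldehyde
Product: 2 2-(benzyloxy)-3,4-dimethoxybenzaldehyde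
Conditions: BnBr, K2CO3, DMF, 60 °C
Reagents that add atoms: benzyl bromide, BrCc1ccccc1
Why: Williamson ether synthesis, in which carbonate in DMF breaks the hydrogen bond of the ortho-hydroxy aldehyde and the phenoxide displaces bromide (SN2), masking the future O1 with a group that hydrogenolysis removes later.

**Step 2**
Reactants: 2 2-(benzyloxy)-3,4-dimethoxybenzaldehyde
Product: 3 (E)-2-(benzyloxy)-3,4-dimethoxybenzaldehyde oxime
Conditions: NH2OH·HCl, NaOAc, EtOH–H2O, rt
Reagents that add atoms: hydroxylamine hydrochloride, NO.Cl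
Why: Oxime condensation of an aromatic aldehyde under acetate buffering should give the thermodynamically preferred E aldoxime, and the ethers are inert.

**Step 3**
Reactants: 4 3-hydroxy-4,5-dimethoxybenzaldehyde
Product: 5 3-(benzyloxy)-4,5-dimethoxybenzaldehyde
Conditions: BnBr, K2CO3, DMF, rt to 50 °C
Reagents that add atoms: benzyl bromide, BrCc1ccccc1
Why: Williamson ether synthesis on an unhindered phenol, needed because a free phenol would be dearomatised by the oxidant of step 5.

**Step 4**
Reactants: 5 3-(benzyloxy)-4,5-dimethoxybenzaldehyde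
Product: 6 1-(benzyloxy)-5-ethynyl-2,3-dimethoxybenzene
Conditions: dimethyl (1-diazo-2-oxopropyl)phosphonate, K2CO3, MeOH, rt
Reagents that add atoms: dimethyl (1-diazo-2-oxopropyl)phosphonate, COP(=O)(OC)C(=[N+]=[N-])C(C)=O
Why: Ohira–Bestmann variant of the Seyferth–Gilbert homologation, in which methanolysis frees the diazophosphonate anion, this adds to the non-enolisable aldehyde, and phosphate elimination, loss of N2 and a 1,2-hydrogen shift give the terminal alkyne under conditions that leave the ethers alone.

**Step 5**
Reactants: 3 (E)-2-(benzyloxy)-3,4-dimethoxybenzaldehyde oxime (slight excess); 6 1-(benzyloxy)-5-ethynyl-2,3-dimethoxybenzene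
Product: 8 3-[2-(benzyloxy)-3,4-dimethoxyphenyl]-5-[3-(benzyloxy)-4,5-dimethoxyphenyl]isoxazole, via nitrile oxide 7 (not isolated)
Conditions: PhI(OAc)2 (added slowly), TFA (cat.), MeOH–CH2Cl2, 0 °C to rt
Reagents that add atoms: none
Why: Ligand exchange of the oxime on the trivalent iodine centre, followed by loss of iodobenzene and acetic acid, dehydrogenates 3 to nitrile oxide 7, and an oxidant without electrophilic chlorine is chosen because hypochlorite or NCS could chlorinate the two trialkoxyarenes. Dipole 7 then adds to alkyne 6 in a concerted, asynchronous Huisgen 1,3-dipolar [3+2] cycloaddition that makes the isoxazole C3–C4 bond (the later flavone C4–C3 bond) and the O1–C5 bond (oxygen on the later C2) at once; the closest known reaction type is the addition of aryl nitrile oxides to arylacetylenes giving 3,5-diarylisoxazoles. The five-membered ring is closed intermolecularly by this cycloaddition, with three atoms (C, N, O) from the dipole and two from the alkyne, and it is aromatic as formed, so no later oxidation is needed. No stereocentre arises. The selectivity required is regiochemical: the dipole carbon bonds to the unsubstituted alkyne terminus, which has the larger HOMO coefficient and the smaller steric demand, so ring B lands on C5 beside oxygen and ring A on C3, the placement that later puts ring A on flavone C4 and ring B on C2. Slow addition of the oxidant keeps 7 dilute and its ortho-benzyloxy group shields the dipole carbon, so dimerisation should lag behind the cycloaddition, and both phenols are benzylated so that the iodane finds no phenol to dearomatise.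

**Step 6**
Reactants: 8 3-[2-(benzyloxy)-3,4-dimethoxyphenyl]-5-[3-(benzyloxy)-4,5-dimethoxyphenyl]isoxazole
Product: 9 (Z)-3-amino-3-(2-hydroxy-3,4-dimethoxyphenyl)-1-(3-hydroxy-4,5-dimethoxyphenyl)prop-2-en-1-one
Conditions: H2 (3 atm), 10% Pd/C, EtOH–THF, rt; filtered, concentrated and used crude
Reagents that add atoms: none
Why: Catalytic hydrogenolysis cleaves the weak isoxazole N–O bond and both benzylic C–O bonds in one operation, while the vinylogous amide formed (held Z by an N–H···O=C hydrogen bond) and the aryl methyl ethers resist further reduction.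

**Step 7**
Reactants: 9 (Z)-3-amino-3-(2-hydroxy-3,4-dimethoxyphenyl)-1-(3-hydroxy-4,5-dimethoxyphenyl)prop-2-en-1-one
Product: 11 3'-hydroxy-4',5',7,8-tetramethoxyflavone, via 1,3-diketone 10 (not isolated)
Conditions: 2 M aq HCl, EtOH, reflux
Reagents that add atoms: water, O
Why: Acid hydrolysis of the enaminone (protonation at C3, addition of water at C4, loss of ammonium) gives diketone 10, whose C8a phenol adds to the ring B carbonyl in a 6-exo-trig closure and loses water, which is the classical acid cyclodehydration of 2-hydroxydibenzoylmethanes to flavones; the meta-placed 3'-OH cannot reach a carbonyl and the methyl ethers survive dilute acid.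

**Compound list**
1 | 2-hydroxy-3,4-dimethoxybenzaldehyde | COc1ccc(C=O)c(O)c1OC | starting material
2 | 2-(benzyloxy)-3,4-dimethoxybenzaldehyde | COc1ccc(C=O)c(OCc2ccccc2)c1OC | intermediate
3 | (E)-2-(benzyloxy)-3,4-dimethoxybenzaldehyde oxime | COc1ccc(/C=N/O)c(OCc2ccccc2)c1OC | intermediate
4 | 3-hydroxy-4,5-dimethoxybenzaldehyde | COc1cc(C=O)cc(O)c1OC | starting material
5 | 3-(benzyloxy)-4,5-dimethoxybenzaldehyde | COc1cc(C=O)cc(OCc2ccccc2)c1OC | intermediate
6 | 1-(benzyloxy)-5-ethynyl-2,3-dimethoxybenzene | COc1cc(C#C)cc(OCc2ccccc2)c1OC | intermediate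
7 | 2-(benzyloxy)-3,4-dimethoxybenzonitrile oxide | COc1ccc(C#[N+][O-])c(OCc2ccccc2)c1OC | intermediate
8 | 3-[2-(benzyloxy)-3,4-dimethoxyphenyl]-5-[3-(benzyloxy)-4,5-dimethoxyphenyl]isoxazole | COc1ccc(-c2cc(-c3cc(OC)c(OC)c(OCc4ccccc4)c3)on2)c(OCc2ccccc2)c1OC | intermediate
9 | (Z)-3-amino-3-(2-hydroxy-3,4-dimethoxyphenyl)-1-(3-hydroxy-4,5-dimethoxyphenyl)prop-2-en-1-one | COc1ccc(/C(N)=C/C(=O)c2cc(O)c(OC)c(OC)c2)c(O)c1OC | intermediate
10 | 1-(2-hydroxy-3,4-dimethoxyphenyl)-3-(3-hydroxy-4,5-dimethoxyphenyl)propane-1,3-dione | COc1ccc(C(=O)CC(=O)c2cc(O)c(OC)c(OC)c2)c(O)c1OC | intermediate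
11 | 3'-hydroxy-4',5',7,8-tetramethoxyflavone, 2-(3-hydroxy-4,5-dimethoxyphenyl)-7,8-dimethoxy-4H-chromen-4-one | COc1cc(-c2cc(=O)c3ccc(OC)c(OC)c3o2)cc(O)c1OC | target

**Step count**
Total steps: 7. Longest linear sequence: 5 steps (steps 1, 2, 5, 6, 7 or steps 3, 4, 5, 6, 7).

**Steps most likely to fail**

Step 5. The cycloaddition is slowed by the ortho substituent on the dipole. Dimerisation of the nitrile oxide, or oxidation of the electron-rich arenes by the iodane, may then outrun it.
- The fallback sets out from 6 and 2 and comes back at 8. It makes the C–C bond by acetylide addition and closes the isoxazole by cycloisomerisation.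
- Alkyne 6 is lithiated (n-BuLi, THF, −78 °C) and added to aldehyde 2. This gives the racemic propargylic alcohol 1-[2-(benzyloxy)-3,4-dimethoxyphenyl]-3-[3-(benzyloxy)-4,5-dimethoxyphenyl]prop-2-yn-1-ol F1.
- MnO2 in CH2Cl2 oxidises it to the ynone 1-[2-(benzyloxy)-3,4-dimethoxyphenyl]-3-[3-(benzyloxy)-4,5-dimethoxyphenyl]prop-2-yn-1-one F2.
- NH2OH·HCl with pyridine in EtOH converts the ynone into the acetylenic oxime (1E)-1-[2-(benzyloxy)-3,4-dimethoxyphenyl]-3-[3-(benzyloxy)-4,5-dimethoxyphenyl]prop-2-yn-1-one oxime F3. Its hydroxyl should sit syn to the slim alkynyl arm.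
- Catalytic AuCl3 in CH2Cl2 then activates the alkyne for 5-endo-dig attack of the oxime oxygen at the carbon bearing ring B. This gives 8 with the same ring placement.

Step 6. N–O hydrogenolysis of the diarylisoxazole may stall after the benzyl ethers have gone. Pushing the hydrogenation harder may over-reduce the enaminone.
- The fallback sets out from 8 and comes back at 9. It separates the two tasks.
- Mo(CO)6 in MeCN–H2O at reflux cleaves only the N–O bond. This gives (Z)-3-amino-3-[2-(benzyloxy)-3,4-dimethoxyphenyl]-1-[3-(benzyloxy)-4,5-dimethoxyphenyl]prop-2-en-1-one F4.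
- Mild hydrogenolysis (H2, 1 atm, Pd/C, EtOAc–EtOH with a little AcOH) then removes the two benzyl groups and gives 9.

Step 7. Hydrolysis may stall at the vinylogous amide, or the diketone may undergo retro-Claisen fragmentation in hot aqueous acid.
- The fallback sets out from 9 and comes back at 11. It closes ring C first and exchanges nitrogen for oxygen afterwards.
- Anhydrous HCl in dioxane at 60 °C makes the C8a phenol add to the ring B carbonyl with loss of water. This gives 2-(3-hydroxy-4,5-dimethoxyphenyl)-7,8-dimethoxy-4H-chromen-4-imine F5 as its hydrochloride, and no open-chain diketone is ever present.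
- Brief warming of this salt in dilute aqueous acid hydrolyses the C4=N bond and gives 11.

**Further compounds**
F1 | step 5 | 1-[2-(benzyloxy)-3,4-dimethoxyphenyl]-3-[3-(benzyloxy)-4,5-dimethoxyphenyl]prop-2-yn-1-ol (racemic) | COc1ccc(C(O)C#Cc2cc(OC)c(OC)c(OCc3ccccc3)c2)c(OCc2ccccc2)c1OC
F2 | step 5 | 1-[2-(benzyloxy)-3,4-dimethoxyphenyl]-3-[3-(benzyloxy)-4,5-dimethoxyphenyl]prop-2-yn-1-one | COc1ccc(C(=O)C#Cc2cc(OC)c(OC)c(OCc3ccccc3)c2)c(OCc2ccccc2)c1OC
F3 | step 5 | (1E)-1-[2-(benzyloxy)-3,4-dimethoxyphenyl]-3-[3-(benzyloxy)-4,5-dimethoxyphenyl]prop-2-yn-1-one oxime | COc1ccc(/C(C#Cc2cc(OC)c(OC)c(OCc3ccccc3)c2)=N/O)c(OCc2ccccc2)c1OC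
F4 | step 6 | (Z)-3-amino-3-[2-(benzyloxy)-3,4-dimethoxyphenyl]-1-[3-(benzyloxy)-4,5-dimethoxyphenyl]prop-2-en-1-one | COc1ccc(/C(N)=C/C(=O)c2cc(OC)c(OC)c(OCc3ccccc3)c2)c(OCc2ccccc2)c1OC
F5 | step 7 | 2-(3-hydroxy-4,5-dimethoxyphenyl)-7,8-dimethoxy-4H-chromen-4-imine | COc1cc(-c2cc(=N)c3ccc(OC)c(OC)c3o2)cc(O)c1OC
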